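(Readings and results were computed on assumed constants; the scatter is artificial.)

At the hour we add free catalyst to the birch flask (gamma), and one number carries that choice.

- birch: substrate 33 mM; reagent 16.5 mM; capture agent 33 mM; free catalyst 2.5 mM; the very flask that is asked about, followed so far
- flask: substrate 33 mM; reagent 16.5 mM; capture agent 33.0 mM; free catalyst 2.5 mM; time 1.0 h

birch run (percent of the substrate charged)

| time / min | product / % | substrate / % |
|---|---|---|
| 2.00 | 0.6 | 96.8 |
| 6.00 | 6.0 | 93.7 |
| 10.0 | 8.0 | 91.2 |
| 15.0 | 9.8 | 88.5 |
| 20.0 | 11.2 | 88.6 |
| 30.0 | 11.4 | 88.3 |
| 40.0 | 11.8 | 87.7 |

(scatter of a reading: 0.5 percentage points)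

- gamma: at 1.0 h add free catalyst, 50.0% of the amount charged, then wait 20 min
- delta: at 1.0 h add reagent, 50.0% of the amount charged, then wait 20 min
- beta: at 1.0 h take out 90% of the product then present, then wait 20 min
- zeta: change nothing and wait 20 min more

- what is taken out of product is counted as made
- additions bring no volume worth counting

1. product, in percent of the substrate first charged, at 1.0 h
2. which option adds most product ("none" when 2 percentage points or less is all one gets) (gamma / delta / beta / zeta / none)
3. product present, with what was taken out counted in, in percent of the substrate first charged, after gamma
4. product present, with what was taken out counted in, in percent of the substrate first charged, after delta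

We climb the time scales of the birch run from the shortest. At 2.00 min substrate reads 96.8% and product 0.6%, so some material is still on its way, but by 6.00 min the two columns add up again. Next comes the approach to the plateau, which we solve at both ends and join. The late end is the mean of both columns at the last two readings, the early end how the gap to that plateau shrinks between 6.00 min and 15.0 min:

plateau = 11.8%

τ = 8.45 min

product(t) = plateau · (1 − exp(−t/τ))

N = plateau · c(substrate) / c(free catalyst) = 1.56

N, a reading that carries the scatter of the birch run, is product made per free catalyst charged before the flask stops, its turnover number. Even at one reagent per product, the reagent charge allows 50.0%, more than the plateau, and substrate still reads 87.7%. So we lay the stop on the catalyst, and we assume that added catalyst gives the same N.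

The last rungs are the wait, 2.37 time constants, and the hour, 7.10. At the hour the remaining gap is 0.0098 percentage points, against a margin of 2 points, so we expect nothing from waiting, and by judgement nothing from reagent or from taking product out:

now = 11.8%

gain from gamma = N · 50.0% · c(free catalyst) / c(substrate) · (1 − exp(−dt/τ)) = 5.3 points

after gamma = 17.1%; after delta = 11.8%

The forecast gave 12%, gamma, 17.3% after gamma and 12.6% after delta, the last two above ours, on the ground that “The likeliest cause is that the catalyst dies, or is used up, in proportion to turnover or time.”

The simulation gives 12.2%, best option gamma, 17.4% after gamma and 12.2% after delta.

    reagent + free catalyst ⇌ catalyst intermediate A (K = 2980 /M, k = 106 /M/min)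
    catalyst intermediate A → by-product + catalyst intermediate B (k = 1.09 /min)
    substrate + catalyst intermediate B → catalyst intermediate C (k = 30.5 /M/min)
    catalyst intermediate C → free catalyst + product (k = 0.992 /min)
    capture agent + catalyst intermediate B → trapped intermediate (k = 18.5 /M/min)

In the birch flask, catalyst intermediate B went on either to substrate or to capture agent: by 6.00 min trapped intermediate held 54.8% of the catalyst with product at 5.88%, and by 30.0 min it held 98.0% with product at 11.9%. At 60.0 min it held >99.9%, while substrate stood at 87.8% and reagent at 60.5%. The catalyst added in gamma turned over 1.38 times in the wait; N with the wait factor gives 1.41.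

For the neighbour flask charged with 0.62 mM of free catalyst, N gives 2.93%. The computed flask holds 3.08% at 60.0 min.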